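The trimethylcyclohexene ring is cut into two three-carbon halves, C(CH3)=CH–CH2 and CH2–C(CH3)2–CH, which meet at two ring bonds. One palladium catalyst forms both in one operation: a neopentyl zinc reagent is allylated by (Z)-1-bromo-3-iodobut-2-ene, and the iodoalkene thus placed closes the six-membered ring by an enantioselective 6-exo Heck reaction onto a (Z)-allylsilane, setting the ring stereocentre and leaving a vinyl handle. The step exploits the quaternary C(CH3)2 ring carbon, whose CH2 neighbour carries no β-hydrogen and whose CH neighbour is reached intramolecularly. The precursor is an acyclic bromo allylsilane. B-alkyl Suzuki coupling then adds the side chain, whose acetoxy aldehyde end comes from a Sharpless epoxide.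

Key step: step 5

Assumption: the Wittig reaction of step 2 is taken to give mainly the (Z)-allylsilane and (R)-BINAP to give the (S)-configured ring carbon in step 5; should a pilot run show the opposite sense of induction, (S)-BINAP is used and nothing else changes.

Step 1
Reactants: 1 3-bromo-2,2-dimethylpropan-1-ol
Product: 2 3-bromo-2,2-dimethylpropanal
Conditions: TEMPO (cat.), PhI(OAc)2, CH2Cl2, rt
Reagents that add atoms: none
Why: Nitroxyl-catalysed alcohol oxidation should stop at the aldehyde, which has no α-hydrogen and so can neither enolise nor lose bromide.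

Step 2
Reactants: 2 3-bromo-2,2-dimethylpropanal; 3 methyl(triphenyl)phosphonium bromide; 4 (iodomethyl)trimethylsilane
Product: 8 [(2Z)-5-bromo-4,4-dimethylpent-2-en-1-yl](trimethyl)silane, via methylidenephosphorane 5 (not isolated), via silylethylphosphonium iodide 6 (not isolated), via silylethylidene ylide 7 (not isolated)
Conditions: 3, n-BuLi, THF, 0 °C; 4, 0 °C to rt; n-BuLi, −78 °C; 2, −78 °C to rt
Reagents that add atoms: none
Why: Wittig olefination with a β-silyl ylide built in the flask (ylide alkylation, then deprotonation) should give mainly the (Z)-allylsilane from the non-stabilised ylide, the neopentyl bromide being inert to it.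

Step 3
Reactants: 9 but-2-yn-1-ol
Product: 11 (2Z)-3-iodobut-2-en-1-ol, via cyclic alkenylaluminate 10 (not isolated)
Conditions: NaAlH2(OCH2CH2OCH3)2, THF, 0 °C to rt; I2, THF, −78 °C to 0 °C
Reagents that add atoms: iodine II
Why: Hydroxyl-directed trans-hydroalumination forms a five-membered alkenylaluminate that holds aluminium on C3 cis to the CH2O group, and iododealumination with retention should give the (Z)-iodoalkene.

Step 4
Reactants: 11 (2Z)-3-iodobut-2-en-1-ol
Product: 12 (2Z)-1-bromo-3-iodobut-2-ene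
Conditions: CBr4, PPh3, CH2Cl2, 0 °C
Reagents that add atoms: tetrabromomethane BrC(Br)(Br)Br
Why: Appel bromination of the primary allylic alcohol under neutral conditions should keep the alkene geometry.

Step 5
Reactants: 8 [(2Z)-5-bromo-4,4-dimethylpent-2-en-1-yl](trimethyl)silane; 12 (2Z)-1-bromo-3-iodobut-2-ene
Product: 16 (6S)-6-ethenyl-1,5,5-trimethylcyclohex-1-ene, via Grignard reagent 13 (not isolated), via alkylzinc bromide 14 (not isolated), via iododiene 15 (not isolated)
Conditions: Mg, THF, 45 °C; ZnBr2, 0 °C; added to 12, Pd2(dba)3 (2.5 mol%), (R)-BINAP (6 mol%), THF/NMP, 0 °C, then 70 °C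
Reagents that add atoms: none
Why: Proposed new method: zerovalent palladium ionises the allylic bromide of 12 much faster than it inserts into the C–I bond, the neopentyl zinc reagent 14 transmetalates and C(sp3)–C(sp3) reductive elimination at the unsubstituted allyl terminus gives 15, whereupon the same catalyst inserts into the alkenyl iodide, adds across the (Z)-alkene and is released by loss of iodotrimethylsilane from the β-silyl alkylpalladium, so that no palladium hydride and no base are involved. The closest known reaction types are the palladium-catalysed allylation of alkylzinc halides and the silane-terminated asymmetric intramolecular Heck reaction, which have not been joined in one catalytic domino (3+3) annulation. The cyclohexene ring is closed in the 6-exo-trig mode, the (Z)-geometry of the iodoalkene placing palladium cis to the tether. The new stereocentre C6 of 16 is set in the carbopalladation, where the chiral bisphosphine on palladium selects one enantiotopic face of the alkene. The step needs allyl-over-alkenyl chemoselectivity and SN2 regioselectivity in its first stage, secured by the far more reactive allylic bromide, the fully substituted iodine-bearing allyl terminus and the use of no excess of 14, whose CH2–Zn carbon has no β-hydrogen. The silyl group steers the elimination away from the new stereocentre to the vinyl group and the gem-dimethyl group favours ring closure.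

Step 6
Reactants: 9 but-2-yn-1-ol
Product: 18 (2E)-3-iodobut-2-en-1-ol, via alkenylzirconocene 17 (not isolated)
Conditions: i-Bu2AlH (1 equiv), THF, 0 °C; Cp2ZrCl2, i-Bu2AlH, THF, 0 °C to rt; I2, −78 °C to 0 °C
Reagents that add atoms: iodine II
Why: Hydrozirconation with Schwartz reagent made in the flask is a syn addition that should place zirconium on the methyl-bearing carbon remote from the aluminium alkoxide, and iodinolysis with retention gives the (E)-iodoalkene.

Step 7
Reactants: 18 (2E)-3-iodobut-2-en-1-ol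
Product: 19 (2E)-1-bromo-3-iodobut-2-ene
Conditions: CBr4, PPh3, CH2Cl2, 0 °C
Reagents that add atoms: tetrabromomethane BrC(Br)(Br)Br
Why: Appel bromination, as in step 4, should keep the (E)-geometry.

Step 8
Reactants: 20 2-methylprop-2-en-1-ol; 19 (2E)-1-bromo-3-iodobut-2-ene
Product: 22 2-[(3E)-4-iodopent-3-en-1-yl]prop-2-en-1-ol, via dilithio alkoxide 21 (not isolated)
Conditions: n-BuLi (2.0 equiv), TMEDA, Et2O, 0 °C to rt; 19, THF, −78 °C to 0 °C
Reagents that add atoms: none
Why: SN2 alkylation of the C,O-dilithiated methallyl alcohol, an allyl anion with two equivalent termini, by the primary allylic bromide, whose fully substituted iodoalkene end blocks SN2′ attack.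

Step 9
Reactants: 22 2-[(3E)-4-iodopent-3-en-1-yl]prop-2-en-1-ol
Product: 23 [(2R)-2-[(3E)-4-iodopent-3-en-1-yl]oxiran-2-yl]methanol
Conditions: Ti(OiPr)4 (10 mol%), D-(−)-diethyl tartrate (12 mol%), t-BuOOH, 4 Å MS, CH2Cl2, −20 °C
Reagents that add atoms: tert-butyl hydroperoxide CC(C)(C)OO
Why: Sharpless asymmetric epoxidation acts only on the allylic alcohol, and the D-(−)-tartrate ligand should deliver oxygen to the face that gives the (R)-epoxide, which becomes the quaternary stereocentre.

Step 10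
Reactants: 23 [(2R)-2-[(3E)-4-iodopent-3-en-1-yl]oxiran-2-yl]methanol
Product: 24 (2S)-2-[(3E)-4-iodopent-3-en-1-yl]oxirane-2-carbaldehyde
Conditions: Dess–Martin periodinane, NaHCO3, CH2Cl2, 0 °C to rt
Reagents that add atoms: none
Why: Buffered Dess–Martin oxidation should give the epoxy aldehyde, which has no α-hydrogen and so cannot epimerise (the descriptor changes only by the priority rules).

Step 11
Reactants: 24 (2S)-2-[(3E)-4-iodopent-3-en-1-yl]oxirane-2-carbaldehyde
Product: 25 (2R)-2-ethynyl-2-[(3E)-4-iodopent-3-en-1-yl]oxirane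
Conditions: dimethyl (1-diazo-2-oxopropyl)phosphonate, K2CO3, MeOH, 0 °C to rt
Reagents that add atoms: dimethyl (1-diazo-2-oxopropyl)phosphonate COP(=O)(OC)C(=[N+]=[N-])C(C)=O
Why: Ohira–Bestmann homologation should turn the aldehyde into the terminal alkyne under mild carbonate conditions that leave the epoxide and its stereocentre alone.

Step 12
Reactants: 25 (2R)-2-ethynyl-2-[(3E)-4-iodopent-3-en-1-yl]oxirane
Product: 26 (3R,6E)-7-iodo-3-{[(4-methoxyphenyl)methoxy]methyl}oct-6-en-1-yn-3-ol
Conditions: 4-methoxybenzyl alcohol, NaH, DMF, 50 °C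
Reagents that add atoms: 4-methoxybenzyl alcohol COc1ccc(CO)cc1
Why: Base-mediated SN2 opening of the 2,2-disubstituted epoxide by the alkoxide at the unhindered CH2 carbon leaves the C–O bond at the stereocentre intact, so its configuration is kept.

Step 13
Reactants: 16 (6S)-6-ethenyl-1,5,5-trimethylcyclohex-1-ene; 26 (3R,6E)-7-iodo-3-{[(4-methoxyphenyl)methoxy]methyl}oct-6-en-1-yn-3-ol
Product: 28 (3R,6E)-3-{[(4-methoxyphenyl)methoxy]methyl}-7-methyl-9-[(1S)-2,6,6-trimethylcyclohex-2-en-1-yl]non-6-en-1-yn-3-ol, via alkylborane 27 (not isolated)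
Conditions: 16 (slight excess), 9-BBN-H, THF, rt; then 26, PdCl2(dppf) (5 mol%), AsPh3, Cs2CO3, DMF/H2O, rt
Reagents that add atoms: none
Why: 9-BBN-H hydroborates only the monosubstituted alkene of 16, and B-alkyl Suzuki–Miyaura coupling with the alkenyl iodide should proceed with retention of the (E)-geometry, neither stereocentre being touched.

Step 14
Reactants: 28 (3R,6E)-3-{[(4-methoxyphenyl)methoxy]methyl}-7-methyl-9-[(1S)-2,6,6-trimethylcyclohex-2-en-1-yl]non-6-en-1-yn-3-ol
Product: 29 (3R,6E)-3-{[(4-methoxyphenyl)methoxy]methyl}-7-methyl-9-[(1S)-2,6,6-trimethylcyclohex-2-en-1-yl]non-6-en-1-yn-3-yl acetate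
Conditions: Ac2O, DMAP, Et3N, CH2Cl2, rt
Reagents that add atoms: acetic anhydride CC(=O)OC(C)=O
Why: DMAP-catalysed acylation of the tertiary propargylic alcohol, placed after the coupling so that no propargylic ester meets zerovalent palladium, breaks no bond at the stereocentre.

Step 15
Reactants: 29 (3R,6E)-3-{[(4-methoxyphenyl)methoxy]methyl}-7-methyl-9-[(1S)-2,6,6-trimethylcyclohex-2-en-1-yl]non-6-en-1-yn-3-yl acetate
Product: 31 potassium [(1E,3R,6E)-3-acetoxy-3-{[(4-methoxyphenyl)methoxy]methyl}-7-methyl-9-[(1S)-2,6,6-trimethylcyclohex-2-en-1-yl]nona-1,6-dien-1-yl]trifluoroborate, via pinacol boronate 30 (not isolated)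
Conditions: HBpin, Cy2BH (10 mol%), THF, rt; then KHF2, MeOH/H2O, rt
Reagents that add atoms: pinacolborane CC1(C)OBOC1(C)C; potassium hydrogen difluoride F.[F-].[K+]
Why: Dialkylborane-catalysed syn, anti-Markovnikov hydroboration of the terminal alkyne (the trisubstituted alkenes do not react) should give the (E)-alkenylboronate, which KHF2 converts into the stable trifluoroborate.

Step 16
Reactants: 31 potassium [(1E,3R,6E)-3-acetoxy-3-{[(4-methoxyphenyl)methoxy]methyl}-7-methyl-9-[(1S)-2,6,6-trimethylcyclohex-2-en-1-yl]nona-1,6-dien-1-yl]trifluoroborate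
Product: 32 (1E,3R,6E)-3-{[(4-methoxyphenyl)methoxy]methyl}-7-methyl-9-[(1S)-2,6,6-trimethylcyclohex-2-en-1-yl]nona-1,6-diene-1,3-diyl diacetate
Conditions: AcOH, Cu(OAc)2 (cat.), DMAP, 4 Å MS, O2 (1 atm), MeCN, 40 °C
Reagents that add atoms: acetic acid CC(=O)O
Why: Chan–Lam-type oxidative copper-catalysed C–O coupling of the alkenyltrifluoroborate with the carboxylic acid is stereoretentive and should give the (E)-enol acetate without any enolate, so the β-acetoxy group cannot be eliminated.

Step 17
Reactants: 32 (1E,3R,6E)-3-{[(4-methoxyphenyl)methoxy]methyl}-7-methyl-9-[(1S)-2,6,6-trimethylcyclohex-2-en-1-yl]nona-1,6-diene-1,3-diyl diacetate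
Product: 33 (1E,3R,6E)-3-(hydroxymethyl)-7-methyl-9-[(1S)-2,6,6-trimethylcyclohex-2-en-1-yl]nona-1,6-diene-1,3-diyl diacetate
Conditions: DDQ, CH2Cl2/pH 7 buffer, 0 °C
Reagents that add atoms: none
Why: Oxidative cleavage of the 4-methoxybenzyl ether by DDQ under buffered conditions should spare the enol acetate, the tertiary acetate and the alkenes and keep acetyl migration slow.

Step 18
Reactants: 33 (1E,3R,6E)-3-(hydroxymethyl)-7-methyl-9-[(1S)-2,6,6-trimethylcyclohex-2-en-1-yl]nona-1,6-diene-1,3-diyl diacetate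
Product: 34 (1E,3R,6E)-3-formyl-7-methyl-9-[(1S)-2,6,6-trimethylcyclohex-2-en-1-yl]nona-1,6-diene-1,3-diyl diacetate
Conditions: Dess–Martin periodinane, NaHCO3, CH2Cl2, 0 °C
Reagents that add atoms: none
Why: Buffered Dess–Martin oxidation of the primary alcohol, run at once on crude 33 to forestall acetyl migration, should give the aldehyde, which has no α-hydrogen.

Compound list

1 | 3-bromo-2,2-dimethylpropan-1-ol | OCC(C)(C)CBr | starting material
2 | 3-bromo-2,2-dimethylpropanal | O=CC(C)(C)CBr | intermediate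
3 | methyl(triphenyl)phosphonium bromide | C[P+](c1ccccc1)(c1ccccc1)c1ccccc1.[Br-] | starting material
4 | (iodomethyl)trimethylsilane | C[Si](C)(C)CI | starting material
5 | methylidene(triphenyl)phosphorane | C=P(c1ccccc1)(c1ccccc1)c1ccccc1 | intermediate
6 | triphenyl[2-(trimethylsilyl)ethyl]phosphonium iodide | C[Si](C)(C)CC[P+](c1ccccc1)(c1ccccc1)c1ccccc1.[I-] | intermediate
7 | triphenyl[2-(trimethylsilyl)ethylidene]phosphorane | C[Si](C)(C)CC=P(c1ccccc1)(c1ccccc1)c1ccccc1 | intermediate
8 | [(2Z)-5-bromo-4,4-dimethylpent-2-en-1-yl](trimethyl)silane | C[Si](C)(C)C/C=C\C(C)(C)CBr | intermediate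
9 | but-2-yn-1-ol | CC#CCO | starting material
10 | sodium 2,2-bis(2-methoxyethoxy)-3-methyl-2,5-dihydro-1,2-oxaaluminol-2-uide (cyclic (Z)-alkenylaluminate) | CC1=CCO[Al-]1(OCCOC)OCCOC.[Na+] | intermediate
11 | (2Z)-3-iodobut-2-en-1-ol | C/C(I)=C/CO | intermediate
12 | (2Z)-1-bromo-3-iodobut-2-ene | C/C(I)=C/CBr | intermediate
13 | bromo[(3Z)-2,2-dimethyl-5-(trimethylsilyl)pent-3-en-1-yl]magnesium | C[Si](C)(C)C/C=C\C(C)(C)C[Mg]Br | intermediate
14 | bromo[(3Z)-2,2-dimethyl-5-(trimethylsilyl)pent-3-en-1-yl]zinc | C[Si](C)(C)C/C=C\C(C)(C)C[Zn]Br | intermediate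
15 | [(2Z,7Z)-8-iodo-4,4-dimethylnona-2,7-dien-1-yl](trimethyl)silane | C[Si](C)(C)C/C=C\C(C)(C)CC/C=C(/C)I | intermediate
16 | (6S)-6-ethenyl-1,5,5-trimethylcyclohex-1-ene | C=C[C@@H]1C(C)=CCCC1(C)C | intermediate
17 | chlorobis(cyclopentadienyl)[(2E)-4-[(diisobutylalumanyl)oxy]but-2-en-2-yl]zirconium | C/C(=C\CO[Al](CC(C)C)CC(C)C)[Zr](Cl)(C1C=CC=C1)C1C=CC=C1 | intermediate
18 | (2E)-3-iodobut-2-en-1-ol | C/C(I)=C\CO | intermediate
19 | (2E)-1-bromo-3-iodobut-2-ene | C/C(I)=C\CBr | intermediate
20 | 2-methylprop-2-en-1-ol | CC(=C)CO | starting material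
21 | lithium 2-(lithiomethyl)prop-2-en-1-olate | [Li]CC(=C)CO[Li] | intermediate
22 | 2-[(3E)-4-iodopent-3-en-1-yl]prop-2-en-1-ol | C=C(CO)CC/C=C(\C)I | intermediate
23 | [(2R)-2-[(3E)-4-iodopent-3-en-1-yl]oxiran-2-yl]methanol | OC[C@@]1(CC/C=C(\C)I)OC1 | intermediate
24 | (2S)-2-[(3E)-4-iodopent-3-en-1-yl]oxirane-2-carbaldehyde | O=C[C@@]1(CC/C=C(\C)I)OC1 | intermediate
25 | (2R)-2-ethynyl-2-[(3E)-4-iodopent-3-en-1-yl]oxirane | C#C[C@@]1(CC/C=C(\C)I)OC1 | intermediate
26 | (3R,6E)-7-iodo-3-{[(4-methoxyphenyl)methoxy]methyl}oct-6-en-1-yn-3-ol | C#C[C@@](COCc1ccc(OC)cc1)(CC/C=C(\C)I)O | intermediate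
27 | 9-{2-[(1S)-2,6,6-trimethylcyclohex-2-en-1-yl]ethyl}-9-borabicyclo[3.3.1]nonane | C(C[C@@H]1C(C)=CCCC1(C)C)B1C2CCCC1CCC2 | intermediate
28 | (3R,6E)-3-{[(4-methoxyphenyl)methoxy]methyl}-7-methyl-9-[(1S)-2,6,6-trimethylcyclohex-2-en-1-yl]non-6-en-1-yn-3-ol | C#C[C@@](COCc1ccc(OC)cc1)(CC/C=C(\C)CC[C@@H]1C(C)=CCCC1(C)C)O | intermediate
29 | (3R,6E)-3-{[(4-methoxyphenyl)methoxy]methyl}-7-methyl-9-[(1S)-2,6,6-trimethylcyclohex-2-en-1-yl]non-6-en-1-yn-3-yl acetate | C#C[C@@](COCc1ccc(OC)cc1)(CC/C=C(\C)CC[C@@H]1C(C)=CCCC1(C)C)OC(C)=O | intermediate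
30 | (1E,3R,6E)-3-{[(4-methoxyphenyl)methoxy]methyl}-7-methyl-1-(4,4,5,5-tetramethyl-1,3,2-dioxaborolan-2-yl)-9-[(1S)-2,6,6-trimethylcyclohex-2-en-1-yl]nona-1,6-dien-3-yl acetate | CC1(C)OB(/C=C/[C@@](COCc2ccc(OC)cc2)(CC/C=C(\C)CC[C@@H]2C(C)=CCCC2(C)C)OC(C)=O)OC1(C)C | intermediate
31 | potassium [(1E,3R,6E)-3-acetoxy-3-{[(4-methoxyphenyl)methoxy]methyl}-7-methyl-9-[(1S)-2,6,6-trimethylcyclohex-2-en-1-yl]nona-1,6-dien-1-yl]trifluoroborate | [K+].F[B-](F)(F)/C=C/[C@@](COCc1ccc(OC)cc1)(CC/C=C(\C)CC[C@@H]1C(C)=CCCC1(C)C)OC(C)=O | intermediate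
32 | (1E,3R,6E)-3-{[(4-methoxyphenyl)methoxy]methyl}-7-methyl-9-[(1S)-2,6,6-trimethylcyclohex-2-en-1-yl]nona-1,6-diene-1,3-diyl diacetate | CC(=O)O/C=C/[C@@](COCc1ccc(OC)cc1)(CC/C=C(\C)CC[C@@H]1C(C)=CCCC1(C)C)OC(C)=O | intermediate
33 | (1E,3R,6E)-3-(hydroxymethyl)-7-methyl-9-[(1S)-2,6,6-trimethylcyclohex-2-en-1-yl]nona-1,6-diene-1,3-diyl diacetate | CC(=O)O/C=C/[C@@](CO)(CC/C=C(\C)CC[C@@H]1C(C)=CCCC1(C)C)OC(C)=O | intermediate
34 | (1E,3R,6E)-3-formyl-7-methyl-9-[(1S)-2,6,6-trimethylcyclohex-2-en-1-yl]nona-1,6-diene-1,3-diyl diacetate | CC(=O)O/C=C/[C@@](C=O)(CC/C=C(\C)CC[C@@H]1C(C)=CCCC1(C)C)OC(C)=O | target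

Total step count: 18. Longest linear sequence: 13 steps (steps 6 to 12, then 13 to 18).

Steps most likely to fail

1. Step 5 (proposed new method). Zerovalent palladium may insert into the alkenyl iodide before the allylic coupling is complete, which would join the zinc-bearing carbon to the wrong carbon. The (Z)-iodoalkene geometry may be lost through π-allyl isomerisation, and facial selectivity in the carbopalladation may be poor in the halide-rich medium. The fallback sets out from 8 and 12 and comes back at 16, making the two bonds in two separate, known operations. Grignard reagent 13 is coupled with 12 under copper catalysis (Li2CuCl4, THF, −20 °C), an SN2 reaction at the allylic bromide that leaves the iodoalkene untouched, and iododiene 15 is isolated. A silane-terminated asymmetric Heck cyclisation under cationic conditions (Pd2(dba)3, (R)-BINAP, Ag3PO4, DMF, 80 °C) then closes the ring to 16. This fallback makes no compound outside the list (F0).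

2. Step 16. Protodeboronation or homocoupling of the alkenylboron may outrun the C–O coupling, or the (E)-geometry may erode. The fallback sets out from 28 and comes back at 32, making the enol acetate by O-acylation of an aldehyde enolate. The tertiary alcohol is silylated (Et3SiOTf, 2,6-lutidine) to triethyl{[(3R,6E)-3-{[(4-methoxyphenyl)methoxy]methyl}-7-methyl-9-[(1S)-2,6,6-trimethylcyclohex-2-en-1-yl]non-6-en-1-yn-3-yl]oxy}silane F1. Anti-Markovnikov hydroboration–oxidation of the alkyne (Cy2BH; NaBO3·4H2O) gives (3R,6E)-3-{[(4-methoxyphenyl)methoxy]methyl}-7-methyl-3-[(triethylsilyl)oxy]-9-[(1S)-2,6,6-trimethylcyclohex-2-en-1-yl]non-6-enal F2. O-acetylation of its potassium enolate (KN(SiMe3)2, Ac2O, THF, −78 °C), in which the silyloxy group is too poor a leaving group for β-elimination and the bulky quaternary carbon should favour the (E)-isomer, gives (1E,3R,6E)-3-{[(4-methoxyphenyl)methoxy]methyl}-7-methyl-3-[(triethylsilyl)oxy]-9-[(1S)-2,6,6-trimethylcyclohex-2-en-1-yl]nona-1,6-dien-1-yl acetate F3. HF·pyridine frees (1E,3R,6E)-3-hydroxy-3-{[(4-methoxyphenyl)methoxy]methyl}-7-methyl-9-[(1S)-2,6,6-trimethylcyclohex-2-en-1-yl]nona-1,6-dien-1-yl acetate F4, and acetylation (Ac2O, DMAP, Et3N) returns to 32.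

3. Step 8. The strongly basic dianion may undergo lithium–iodine exchange with the alkenyl iodide or dehydrohalogenate it instead of displacing the allylic bromide. The fallback sets out from 20 and comes back at 22, keeping the iodide out of the alkylation. Dianion 21 is alkylated with 1-bromobut-2-yne to 2-methylidenehept-5-yn-1-ol F5. Hydrozirconation–iodination of the internal alkyne (i-Bu2AlH; Cp2ZrCl2, i-Bu2AlH; I2), in which zirconium should settle on the methyl-bearing alkyne carbon, then gives 22.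

Further compounds

F0 | step 5 | none | none
F1 | step 16 | triethyl{[(3R,6E)-3-{[(4-methoxyphenyl)methoxy]methyl}-7-methyl-9-[(1S)-2,6,6-trimethylcyclohex-2-en-1-yl]non-6-en-1-yn-3-yl]oxy}silane | C#C[C@@](COCc1ccc(OC)cc1)(CC/C=C(\C)CC[C@@H]1C(C)=CCCC1(C)C)O[Si](CC)(CC)CC
F2 | step 16 | (3R,6E)-3-{[(4-methoxyphenyl)methoxy]methyl}-7-methyl-3-[(triethylsilyl)oxy]-9-[(1S)-2,6,6-trimethylcyclohex-2-en-1-yl]non-6-enal | O=CC[C@@](COCc1ccc(OC)cc1)(CC/C=C(\C)CC[C@@H]1C(C)=CCCC1(C)C)O[Si](CC)(CC)CC
F3 | step 16 | (1E,3R,6E)-3-{[(4-methoxyphenyl)methoxy]methyl}-7-methyl-3-[(triethylsilyl)oxy]-9-[(1S)-2,6,6-trimethylcyclohex-2-en-1-yl]nona-1,6-dien-1-yl acetate | CC(=O)O/C=C/[C@@](COCc1ccc(OC)cc1)(CC/C=C(\C)CC[C@@H]1C(C)=CCCC1(C)C)O[Si](CC)(CC)CC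
F4 | step 16 | (1E,3R,6E)-3-hydroxy-3-{[(4-methoxyphenyl)methoxy]methyl}-7-methyl-9-[(1S)-2,6,6-trimethylcyclohex-2-en-1-yl]nona-1,6-dien-1-yl acetate | CC(=O)O/C=C/[C@@](COCc1ccc(OC)cc1)(CC/C=C(\C)CC[C@@H]1C(C)=CCCC1(C)C)O
F5 | step 8 | 2-methylidenehept-5-yn-1-ol | C=C(CO)CCC#CC
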